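The chromanone ring is disconnected at C4–C4a and O1–C8a. This leaves O1, C2, C3 and C4 as an enantiopure (S)-4-aryl-oxetan-2-one carrying ring B, and ring A as 2-fluoro-4-(methoxymethoxy)phenyllithium, a regiodefined equivalent of an aryne. In one flask the aryllithium opens the β-lactone at its acyl carbon and the released C2 alkoxide displaces the ortho fluoride, so C4a and C8a insert into the C4–O1 bond and the four-membered ring grows to the six-membered pyranone while both halves are joined. The step exploits the ortho placement of the C4 carbonyl and O1 on ring A; the C2–O1 bond, and with it the (S) centre, is never broken.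

Key step: step 9

Remark: atom labels follow chroman-4-one numbering (ring A = benzo ring with O1, C4, C4a, C8a; ring B = the 2-aryl group); the stereocentre in the SMILES is read as (2S); Ar below = 2,2-dimethyl-8-(3-methylbut-2-en-1-yl)-2H-chromen-6-yl.

Step 1
Reactants: 1 1-(3-bromo-4-hydroxyphenyl)ethan-1-one
Product: 2 1-{3-bromo-4-[(2-methylbut-3-yn-2-yl)oxy]phenyl}ethan-1-one
Conditions: 3-chloro-3-methylbut-1-yne, K2CO3, KI, CuI (copper iodide, cat.), acetone, 56 °C
Reagents that add atoms: 3-chloro-3-methylbut-1-yne, CC(C)(Cl)C#C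
Why: Copper-assisted Williamson-type O-alkylation of the phenoxide with the tertiary propargylic chloride should give the aryl 1,1-dimethylpropargyl ether without touching the ketone.

Step 2
Reactants: 2 1-{3-bromo-4-[(2-methylbut-3-yn-2-yl)oxy]phenyl}ethan-1-one
Product: 3 1-(8-bromo-2,2-dimethyl-2H-chromen-6-yl)ethan-1-one
Conditions: N,N-diethylaniline, 190 °C
Reagents that add atoms: none
Why: Aromatic propargyl Claisen rearrangement to the only free ortho position, then 1,5-hydrogen shift and 6π oxa-electrocyclization, should close the 2,2-dimethyl-2H-chromene ring, the bromine blocking the other ortho site.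

Step 3
Reactants: 3 1-(8-bromo-2,2-dimethyl-2H-chromen-6-yl)ethan-1-one
Product: 4 1-[2,2-dimethyl-8-(3-methylbut-2-en-1-yl)-2H-chromen-6-yl]ethan-1-one
Conditions: tributyl(3-methylbut-2-en-1-yl)stannane, Pd(PPh3)4 (5 mol %), DMF, 100 °C
Reagents that add atoms: tributyl(3-methylbut-2-en-1-yl)stannane, CC(C)=CC[Sn](CCCC)(CCCC)CCCC
Why: Stille cross-coupling (zerovalent palladium catalysis) of the aryl bromide with the prenylstannane should install the C8 side chain, reductive elimination at the less substituted allyl terminus giving the linear prenyl isomer.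

Step 4
Reactants: 4 1-[2,2-dimethyl-8-(3-methylbut-2-en-1-yl)-2H-chromen-6-yl]ethan-1-one
Product: 5 methyl 3-Ar-3-oxopropanoate
Conditions: NaH, (MeO)2CO, THF, 66 °C; then 1 M HCl
Reagents that add atoms: dimethyl carbonate, COC(=O)OC
Why: Claisen-type C-acylation of the sodium enolate of the methyl ketone with dimethyl carbonate should give the β-keto ester, driven by deprotonation of the product.

Step 5
Reactants: 5 methyl 3-Ar-3-oxopropanoate
Product: 6 methyl (3S)-3-Ar-3-hydroxypropanoate
Conditions: RuCl[(S,S)-TsDPEN](p-cymene) (1 mol %), HCO2H/Et3N (5:2), DMF, 40 °C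
Reagents that add atoms: none
Why: Noyori–Ikariya asymmetric transfer hydrogenation of the aryl ketone should set the future C2 centre, the (S,S)-catalyst delivering hydride to the Re face (aryl group next to the η6-arene, as for acetophenone) to give the (S)-carbinol while the isolated alkenes stay inert.

Step 6
Reactants: 6 methyl (3S)-3-Ar-3-hydroxypropanoate
Product: 7 (3S)-3-Ar-3-hydroxypropanoic acid
Conditions: LiOH, THF/H2O, 0 °C; then 1 M HCl to pH 3, 0 °C
Reagents that add atoms: lithium hydroxide, [Li+].[OH-]
Why: Cold saponification of the methyl ester should give the β-hydroxy acid without retro-aldol cleavage or dehydration, and the stereocentre is not involved.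

Step 7
Reactants: 7 (3S)-3-Ar-3-hydroxypropanoic acid
Product: 8 (4S)-4-Ar-oxetan-2-one
Conditions: PhSO2Cl, pyridine, 0 °C; cold work-up, used at once
Reagents that add atoms: none
Why: β-Lactonization by carboxyl activation (mixed carboxylic–sulfonic anhydride, then 4-exo-trig acyl substitution by the hydroxyl group) leaves the carbinol C–O bond intact, so the (S) configuration should be retained; the electron-rich lactone is kept cold to suppress loss of CO2.

Step 8
Reactants: 9 4-bromo-3-fluorophenol
Product: 10 1-bromo-2-fluoro-4-(methoxymethoxy)benzene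
Conditions: MOMCl, i-Pr2NEt, CH2Cl2, 0 → 23 °C
Reagents that add atoms: chloromethyl methyl ether, COCCl
Why: O-Alkylation of the phenol with chloromethyl methyl ether (acetal protection) masks the acidic OH before lithiation and is stable to organolithium and alkoxide.

Step 9
Reactants: 8 (4S)-4-Ar-oxetan-2-one, 10 1-bromo-2-fluoro-4-(methoxymethoxy)benzene
Product: 14 (2S)-2-Ar-7-(methoxymethoxy)-2,3-dihydro-4H-chromen-4-one, via aryllithium 11 (not isolated), via lithium oxetanolate 12 (not isolated), via lithium keto alkoxide 13 (not isolated)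
Conditions: 10, n-BuLi (1.0 equiv), THF, −78 °C; cannulation into 8 (1.1 equiv), THF, −78 °C; then DMPU, −78 → 23 °C; aq NH4Cl
Reagents that add atoms: n-butyllithium, [Li]CCCC (supplies the lithium of 11–13; none of its atoms remains in 14)
Why: Bromine–lithium exchange on 10 gives aryllithium 11 (kept at −78 °C so that it does not lose LiF to an aryne), which adds to the strained lactone carbonyl of 8 with acyl–oxygen cleavage, the known mode for hard organolithium reagents on β-lactones, to give oxetanolate 12 (transient hemiketal centre, uncontrolled and lost) and then the lithium keto alkoxide 13. On warming with DMPU the alkoxide oxygen should attack C8a, which is ortho to the new C4 ketone and bears fluoride, and close the six-membered ring by intramolecular SNAr (addition–elimination through a Meisenheimer enolate, formally a 6-endo-trig attack on the C4=O/C4a=C8a–F vinylogous acyl fluoride), the known closure of 2-fluoroaryl β-hydroxy ketones to chroman-4-ones. Overall C4a and C8a insert into the acyl C4–O1 bond as in an aryne σ-insertion, but with fixed regiochemistry, so the oxetanone becomes the chromanone and the two fragments are joined in one flask. No stereocentre is created in the product: C2 keeps the (S) configuration of 8 because neither its bond to O1 nor its bond to C3 is broken. The step needs attack at the acyl carbon and not at the benzylic O-alkyl carbon, a single addition, and ring closure faster than retro-aldol cleavage or E1cB dehydration of 13; the hard lithium reagent, inverse addition at −78 °C, the chelated lithium aldolate and the irreversible loss of LiF are relied on for this. The positions of Li and F in 11 place the ketone para and O1 meta to the C7 oxygen.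

Step 10
Reactants: 14 (2S)-2-Ar-7-(methoxymethoxy)-2,3-dihydro-4H-chromen-4-one
Product: 15 (2S)-2-Ar-7-hydroxy-2,3-dihydro-4H-chromen-4-one
Conditions: HCl (cat.), MeOH, 40 °C
Reagents that add atoms: none
Why: Acid-catalysed acetal exchange (methanolysis of the MOM ether) should release the C7 phenol under conditions mild enough for the prenyl and chromene alkenes and for the C2 centre.

Compound list
1 | 1-(3-bromo-4-hydroxyphenyl)ethan-1-one | CC(=O)c1ccc(O)c(Br)c1 | starting material
2 | 1-{3-bromo-4-[(2-methylbut-3-yn-2-yl)oxy]phenyl}ethan-1-one | CC(=O)c1ccc(OC(C)(C)C#C)c(Br)c1 | intermediate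
3 | 1-(8-bromo-2,2-dimethyl-2H-chromen-6-yl)ethan-1-one | CC(=O)c1cc(Br)c2OC(C)(C)C=Cc2c1 | intermediate
4 | 1-[2,2-dimethyl-8-(3-methylbut-2-en-1-yl)-2H-chromen-6-yl]ethan-1-one | CC(=O)c1cc(CC=C(C)C)c2OC(C)(C)C=Cc2c1 | intermediate
5 | methyl 3-[2,2-dimethyl-8-(3-methylbut-2-en-1-yl)-2H-chromen-6-yl]-3-oxopropanoate | COC(=O)CC(=O)c1cc(CC=C(C)C)c2OC(C)(C)C=Cc2c1 | intermediate
6 | methyl (3S)-3-[2,2-dimethyl-8-(3-methylbut-2-en-1-yl)-2H-chromen-6-yl]-3-hydroxypropanoate | COC(=O)C[C@H](O)c1cc(CC=C(C)C)c2OC(C)(C)C=Cc2c1 | intermediate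
7 | (3S)-3-[2,2-dimethyl-8-(3-methylbut-2-en-1-yl)-2H-chromen-6-yl]-3-hydroxypropanoic acid | OC(=O)C[C@H](O)c1cc(CC=C(C)C)c2OC(C)(C)C=Cc2c1 | intermediate
8 | (4S)-4-[2,2-dimethyl-8-(3-methylbut-2-en-1-yl)-2H-chromen-6-yl]oxetan-2-one | O=C1C[C@@H](c2cc(CC=C(C)C)c3OC(C)(C)C=Cc3c2)O1 | intermediate
9 | 4-bromo-3-fluorophenol | Oc1ccc(Br)c(F)c1 | starting material
10 | 1-bromo-2-fluoro-4-(methoxymethoxy)benzene | COCOc1ccc(Br)c(F)c1 | intermediate
11 | [2-fluoro-4-(methoxymethoxy)phenyl]lithium | [Li]c1ccc(OCOC)cc1F | intermediate (not isolated)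
12 | lithium (4S)-4-[2,2-dimethyl-8-(3-methylbut-2-en-1-yl)-2H-chromen-6-yl]-2-[2-fluoro-4-(methoxymethoxy)phenyl]oxetan-2-olate (both C2 epimers) | [Li]OC1(c2ccc(OCOC)cc2F)C[C@@H](c2cc(CC=C(C)C)c3OC(C)(C)C=Cc3c2)O1 | intermediate (not isolated)
13 | lithium (1S)-1-[2,2-dimethyl-8-(3-methylbut-2-en-1-yl)-2H-chromen-6-yl]-3-[2-fluoro-4-(methoxymethoxy)phenyl]-3-oxopropan-1-olate | [Li]O[C@@H](CC(=O)c1ccc(OCOC)cc1F)c1cc(CC=C(C)C)c2OC(C)(C)C=Cc2c1 | intermediate (not isolated)
14 | (2S)-2-[2,2-dimethyl-8-(3-methylbut-2-en-1-yl)-2H-chromen-6-yl]-7-(methoxymethoxy)-2,3-dihydro-4H-chromen-4-one | CC(C)=CCc1cc([C@@H]2CC(=O)c3ccc(OCOC)cc3O2)cc2c1OC(C)(C)C=C2 | intermediate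
15 | (2S)-2-[2,2-dimethyl-8-(3-methylbut-2-en-1-yl)-2H-chromen-6-yl]-7-hydroxy-2,3-dihydro-4H-chromen-4-one | CC(C)=CCc1cc([C@@H]2CC(=O)c3ccc(O)cc3O2)cc2c1OC(C)(C)C=C2 | target

Total step count: 10

Longest linear sequence: 9 steps (steps 1–7, 9 and 10, from 1 to 15); step 8 is a one-step side branch.

Steps most likely to fail

Step 9. The aryllithium may add a second time to the ketone of 13 or enolise the lactone. If the SNAr is slow, the aldolate may undergo retro-aldol cleavage and re-addition (erosion of the C2 configuration) or E1cB dehydration. Residual base may also open the finished chromanone ring reversibly and racemise C2. The fallback uses known chemistry, makes C2–O1 first with inversion and C4–C4a last, and never forms an aldolate. It sets out from 5. Transfer hydrogenation with the enantiomeric catalyst RuCl[(R,R)-TsDPEN](p-cymene) under the conditions of step 5 should give methyl (3R)-3-Ar-3-hydroxypropanoate F1. Mitsunobu etherification with 2-bromo-5-(methoxymethoxy)phenol (Oc1cc(OCOC)ccc1Br; PPh3, DIAD, toluene, 0 °C) should invert the carbinol carbon and give methyl (3S)-3-Ar-3-[2-bromo-5-(methoxymethoxy)phenoxy]propanoate F2. Parham cyclisation (t-BuLi, THF, −100 °C; bromine–lithium exchange, then intramolecular acylation of the aryllithium by the ester) should close the C4–C4a bond and come back to the route at 14.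

Step 7. The benzylic C–O bond of the 4-aryl-β-lactone is activated by the para oxygen of ring B, so ionisation with loss of CO2 may occur during lactonisation, work-up or storage. The fallback avoids the lactone and sets out from 6. Aminolysis with MeNHOMe·HCl and i-PrMgCl (THF, −20 °C) should give the Weinreb amide (3S)-3-Ar-3-hydroxy-N-methoxy-N-methylpropanamide F3. Addition of aryllithium 11 (2.2 equiv, THF, −78 °C; the first equivalent deprotonates the hydroxyl group and the chelated tetrahedral adduct prevents a second addition) should give, after quench, the hydroxy ketone (3S)-3-Ar-1-[2-fluoro-4-(methoxymethoxy)phenyl]-3-hydroxypropan-1-one F4. Ring closure by intramolecular SNAr under separately chosen mild conditions (Cs2CO3, DMF, 23 °C) comes back to the route at 14.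

Step 10. Acid may ionise the benzylic C2–O1 bond (ring opening and loss of configuration) or add methanol to the prenyl and chromene double bonds before the acetal is fully cleaved. The fallback replaces the acid-labile group by one removed under neutral conditions and sets out from 9. O-Allylation (allyl bromide, K2CO3, acetone, 56 °C) should give 1-bromo-2-fluoro-4-(prop-2-en-1-yloxy)benzene F5. The sequence of step 9 with 8 should then give (2S)-2-Ar-7-(prop-2-en-1-yloxy)-2,3-dihydro-4H-chromen-4-one F6. Deallylation by π-allyl transfer to an amine (Pd(PPh3)4, morpholine, THF, 23 °C), conditions under which the chromene ether should stay intact as it does in step 3, gives 15 directly.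

Further compounds
F1 | step 9 | methyl (3R)-3-[2,2-dimethyl-8-(3-methylbut-2-en-1-yl)-2H-chromen-6-yl]-3-hydroxypropanoate | COC(=O)C[C@@H](O)c1cc(CC=C(C)C)c2OC(C)(C)C=Cc2c1
F2 | step 9 | methyl (3S)-3-[2-bromo-5-(methoxymethoxy)phenoxy]-3-[2,2-dimethyl-8-(3-methylbut-2-en-1-yl)-2H-chromen-6-yl]propanoate | COC(=O)C[C@H](Oc1cc(OCOC)ccc1Br)c1cc(CC=C(C)C)c2OC(C)(C)C=Cc2c1
F3 | step 7 | (3S)-3-[2,2-dimethyl-8-(3-methylbut-2-en-1-yl)-2H-chromen-6-yl]-3-hydroxy-N-methoxy-N-methylpropanamide | CON(C)C(=O)C[C@H](O)c1cc(CC=C(C)C)c2OC(C)(C)C=Cc2c1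
F4 | step 7 | (3S)-3-[2,2-dimethyl-8-(3-methylbut-2-en-1-yl)-2H-chromen-6-yl]-1-[2-fluoro-4-(methoxymethoxy)phenyl]-3-hydroxypropan-1-one | O=C(C[C@H](O)c1cc(CC=C(C)C)c2OC(C)(C)C=Cc2c1)c1ccc(OCOC)cc1F
F5 | step 10 | 1-bromo-2-fluoro-4-(prop-2-en-1-yloxy)benzene | C=CCOc1ccc(Br)c(F)c1
F6 | step 10 | (2S)-2-[2,2-dimethyl-8-(3-methylbut-2-en-1-yl)-2H-chromen-6-yl]-7-(prop-2-en-1-yloxy)-2,3-dihydro-4H-chromen-4-one | CC(C)=CCc1cc([C@@H]2CC(=O)c3ccc(OCC=C)cc3O2)cc2c1OC(C)(C)C=C2
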